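**Retrosynthetic overview**
1. Target 22 ⇐ Na/Hg detosylation ⇐ double Mitsunobu esterification (inversion at both C6) of di-O-tosyl α-truxillic diacid 18 with two molecules of 6-epi-incarvilline 15.
2. 18 ⇐ topochemical head-to-tail [2+2] photodimerisation of crystalline O-tosylferulic acid 17 (cyclobutane made in its own branch).
3. 15 ⇐ hydrogenation of the C4=C4a tetrahydropyridine 12 ⇐ acid-catalysed transpositive allylic amination (N–C3) of isopropenyl carbinol 11 ⇐ ketone 10.
4. Key C–C bond (C7a–C1): intermolecular Mukaiyama–Mannich reaction of silyl enol ether 6 with the N-acyliminium ion from 9; 6 ⇐ anti conjugate methylation of (S)-4-silyloxycyclopentenone 4, made from monoacetate 1.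
5. Ring order: cyclopentane (chiral pool) → piperidine (steps 8–9) → cyclobutane (step 13) → ester union (step 14).

Assumption: 1 is bought as the single enantiomer from enzymatic desymmetrisation of the meso diacetate; locants C1–C7a in the explanations follow the cyclopenta[c]pyridine numbering of the alkaloid half (N2, oxygen on C6).

**Step 1**
Reactants: 1 (1S,4R)-cis-4-acetoxycyclopent-2-en-1-ol
Product: 2 (1R,4S)-4-[(tert-butyldimethylsilyl)oxy]cyclopent-2-en-1-yl acetate
Conditions: TBSCl, imidazole, DMF, rt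
Reagents that add atoms: tert-butyldimethylsilyl chloride, CC(C)(C)[Si](C)(C)Cl
Why: Standard silylation of the free secondary alcohol, which fixes the carbinol that later becomes C6 without touching a stereocentre.

**Step 2**
Reactants: 2 (1R,4S)-4-[(tert-butyldimethylsilyl)oxy]cyclopent-2-en-1-yl acetate
Product: 3 (1R,4S)-4-[(tert-butyldimethylsilyl)oxy]cyclopent-2-en-1-ol
Conditions: K2CO3 (0.2 equiv), MeOH, 0 °C → rt
Reagents that add atoms: none
Why: Base-catalysed transesterification (methanolysis) removes the acetate while the silyl ether is inert.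

**Step 3**
Reactants: 3 (1R,4S)-4-[(tert-butyldimethylsilyl)oxy]cyclopent-2-en-1-ol
Product: 4 (4S)-4-[(tert-butyldimethylsilyl)oxy]cyclopent-2-en-1-one
Conditions: Dess–Martin periodinane, CH2Cl2, 0 °C → rt
Reagents that add atoms: none
Why: Dess–Martin oxidation of the allylic alcohol is non-basic, so the β-silyloxy enone forms without elimination and the silyloxy carbon stays S.

**Step 4**
Reactants: 4 (4S)-4-[(tert-butyldimethylsilyl)oxy]cyclopent-2-en-1-one
Product: 6 tert-butyldimethyl{[(1S,2S)-2-methyl-4-[(trimethylsilyl)oxy]cyclopent-3-en-1-yl]oxy}silane, via lithium enolate 5 (not isolated)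
Conditions: Me2CuLi (from MeLi and CuI), Et2O, −78 °C; then TMSCl, Et3N, −78 → 0 °C
Reagents that add atoms: lithium dimethylcuprate, [Li+].C[Cu-]C; chlorotrimethylsilane, C[Si](C)(C)Cl
Why: Cuprate conjugate (Michael-type) addition occurs anti to the silyloxy group and sets the C7 methyl, and O-silylation traps the regiodefined enolate before it can equilibrate and expel silanolate.

**Step 5**
Reactants: 7 methyl carbamate
Product: 9 methyl N-(methoxymethyl)carbamate, via methyl N-(hydroxymethyl)carbamate 8 (not isolated)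
Conditions: (CH2O)n, K2CO3 (cat.), MeOH, 60 °C; then TsOH·H2O (cat.), MeOH, rt
Reagents that add atoms: formaldehyde (as paraformaldehyde), C=O; methanol, CO
Why: N-Hydroxymethylation followed by acid-catalysed N,O-acetal formation gives a bench-stable N-acyliminium precursor.

**Step 6**
Reactants: 6 tert-butyldimethyl{[(1S,2S)-2-methyl-4-[(trimethylsilyl)oxy]cyclopent-3-en-1-yl]oxy}silane and 9 methyl N-(methoxymethyl)carbamate
Product: 10 methyl N-{[(1R,2S,3S)-3-[(tert-butyldimethylsilyl)oxy]-2-methyl-5-oxocyclopentyl]methyl}carbamate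
Conditions: TMSOTf (0.2 equiv), CH2Cl2, −78 → −40 °C
Reagents that add atoms: none
Why: Intermolecular Mukaiyama–Mannich reaction: the N-acyliminium ion from 9 attacks the enol ether carbon anti to the neighbouring methyl, forming the C7a–C1 bond with the trans,trans arrangement that is also thermodynamically preferred at this epimerisable centre.

**Step 7**
Reactants: 10 methyl N-{[(1R,2S,3S)-3-[(tert-butyldimethylsilyl)oxy]-2-methyl-5-oxocyclopentyl]methyl}carbamate
Product: 11 methyl N-{[(1R,2S,3S,5R)-3-[(tert-butyldimethylsilyl)oxy]-5-hydroxy-2-methyl-5-(prop-1-en-2-yl)cyclopentyl]methyl}carbamate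
Conditions: CH2=C(CH3)MgBr (3.5 equiv), CeCl3, THF, −78 °C
Reagents that add atoms: isopropenylmagnesium bromide, C=C(C)[Mg]Br
Why: Organocerium 1,2-addition (Imamoto conditions) is weakly basic, so the β-silyloxy ketone neither enolises nor eliminates; attack anti to the C7a arm gives the drawn carbinol, whose configuration is erased in step 8.

**Step 8**
Reactants: 11 methyl N-{[(1R,2S,3S,5R)-3-[(tert-butyldimethylsilyl)oxy]-5-hydroxy-2-methyl-5-(prop-1-en-2-yl)cyclopentyl]methyl}carbamate
Product: 12 methyl (6S,7S,7aS)-6-[(tert-butyldimethylsilyl)oxy]-4,7-dimethyl-1,3,5,6,7,7a-hexahydro-2H-cyclopenta[c]pyridine-2-carboxylate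
Conditions: camphorsulfonic acid (10 mol %), 4 Å MS, CH2Cl2, 0 °C → rt
Reagents that add atoms: none
Why: Acid-catalysed transpositive (SN1') intramolecular allylic amination: the tertiary allylic cation can be reached by the carbamate nitrogen only at the CH2 terminus (six-membered ring), which gives the tetrasubstituted C4=C4a alkene without creating or disturbing a stereocentre.

**Step 9**
Reactants: 12 methyl (6S,7S,7aS)-6-[(tert-butyldimethylsilyl)oxy]-4,7-dimethyl-1,3,5,6,7,7a-hexahydro-2H-cyclopenta[c]pyridine-2-carboxylate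
Product: 13 methyl (4R,4aS,6S,7S,7aR)-6-[(tert-butyldimethylsilyl)oxy]-4,7-dimethyloctahydro-2H-cyclopenta[c]pyridine-2-carboxylate
Conditions: H2 (50 bar), PtO2, EtOAc, rt
Reagents that add atoms: none
Why: Heterogeneous syn hydrogenation from the convex face (the side of H-7a, opposite the bulky silyloxy group) sets C4 and C4a together, so H-4, H-4a and H-7a end up all cis.

**Step 10**
Reactants: 13 methyl (4R,4aS,6S,7S,7aR)-6-[(tert-butyldimethylsilyl)oxy]-4,7-dimethyloctahydro-2H-cyclopenta[c]pyridine-2-carboxylate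
Product: 14 (4R,4aS,6S,7S,7aR)-6-[(tert-butyldimethylsilyl)oxy]-2,4,7-trimethyloctahydro-1H-cyclopenta[c]pyridine
Conditions: LiAlH4, THF, reflux
Reagents that add atoms: none
Why: Hydride reduction of the methyl carbamate delivers the N-methyl group directly; no stereocentre is involved.

**Step 11**
Reactants: 14 (4R,4aS,6S,7S,7aR)-6-[(tert-butyldimethylsilyl)oxy]-2,4,7-trimethyloctahydro-1H-cyclopenta[c]pyridine
Product: 15 6-epi-incarvilline, (4R,4aS,6S,7S,7aR)-2,4,7-trimethyloctahydro-1H-cyclopenta[c]pyridin-6-ol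
Conditions: Bu4NF, THF, rt
Reagents that add atoms: none
Why: Fluoride-mediated desilylation frees the C6 alcohol with retention.

**Step 12**
Reactants: 16 (E)-ferulic acid
Product: 17 (E)-3-{3-methoxy-4-[(4-methylbenzenesulfonyl)oxy]phenyl}prop-2-enoic acid
Conditions: TsCl, NaOH, THF/H2O, 0 °C → rt; then HCl
Reagents that add atoms: p-toluenesulfonyl chloride, Cc1ccc(cc1)S(=O)(=O)Cl
Why: Schotten–Baumann sulfonylation of the phenoxide (any mixed anhydride at the carboxylate is hydrolysed back) masks the phenol for the Mitsunobu step and gives a crystalline acid for the photodimerisation.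

**Step 13**
Reactants: 17 (E)-3-{3-methoxy-4-[(4-methylbenzenesulfonyl)oxy]phenyl}prop-2-enoic acid (two molecules)
Product: 18 (1α,2α,3β,4β)-2,4-bis{3-methoxy-4-[(4-methylbenzenesulfonyl)oxy]phenyl}cyclobutane-1,3-dicarboxylic acid
Conditions: hν (high-pressure Hg lamp, Pyrex), crystalline powder suspended in hexane, rt
Reagents that add atoms: none
Why: Topochemical [2+2] photocycloaddition: antiparallel head-to-tail neighbours related by an inversion centre in the crystal give the centrosymmetric α-truxillic acid, with each E alkene preserved as a trans aryl/carboxyl pair.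

**Step 14**
Reactants: 18 (1α,2α,3β,4β)-2,4-bis{3-methoxy-4-[(4-methylbenzenesulfonyl)oxy]phenyl}cyclobutane-1,3-dicarboxylic acid and 15 6-epi-incarvilline (2.4 equiv)
Product: 20 di-O-tosylincarvillateine, via monoester 19 (not isolated)
Conditions: PPh3, DEAD, THF, 0 °C → rt
Reagents that add atoms: none
Why: Double Mitsunobu esterification: each carboxylate displaces the activated C6 oxygen by SN2 with inversion (6S → 6R), and since the acid is never activated the cyclobutane stereocentres cannot epimerise.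

**Step 15**
Reactants: 20 di-O-tosylincarvillateine
Product: 22 incarvillateine (CNP0283097.2), via monotosylate 21 (not isolated)
Conditions: Na/Hg (5% Na), Na2HPO4, MeOH, −20 → 0 °C
Reagents that add atoms: none
Why: Buffered single-electron reductive cleavage of the aryl sulfonate S–O bonds frees both phenols without methanolysis of the hindered esters.

**Compound list**
1 | (1S,4R)-cis-4-acetoxycyclopent-2-en-1-ol | O[C@H]1C[C@@H](OC(C)=O)C=C1 | starting material
2 | (1R,4S)-4-[(tert-butyldimethylsilyl)oxy]cyclopent-2-en-1-yl acetate | CC(C)(C)[Si](C)(C)O[C@H]1C[C@@H](OC(C)=O)C=C1 | intermediate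
3 | (1R,4S)-4-[(tert-butyldimethylsilyl)oxy]cyclopent-2-en-1-ol | CC(C)(C)[Si](C)(C)O[C@H]1C[C@@H](O)C=C1 | intermediate
4 | (4S)-4-[(tert-butyldimethylsilyl)oxy]cyclopent-2-en-1-one | CC(C)(C)[Si](C)(C)O[C@H]1CC(=O)C=C1 | intermediate
5 | lithium (3S,4S)-4-[(tert-butyldimethylsilyl)oxy]-3-methylcyclopent-1-en-1-olate | [Li]OC1=C[C@H](C)[C@@H](O[Si](C)(C)C(C)(C)C)C1 | intermediate (not isolated)
6 | tert-butyldimethyl{[(1S,2S)-2-methyl-4-[(trimethylsilyl)oxy]cyclopent-3-en-1-yl]oxy}silane | C[Si](C)(C)OC1=C[C@H](C)[C@@H](O[Si](C)(C)C(C)(C)C)C1 | intermediate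
7 | methyl carbamate | COC(N)=O | starting material
8 | methyl N-(hydroxymethyl)carbamate | COC(=O)NCO | intermediate (not isolated)
9 | methyl N-(methoxymethyl)carbamate | COCNC(=O)OC | intermediate
10 | methyl N-{[(1R,2S,3S)-3-[(tert-butyldimethylsilyl)oxy]-2-methyl-5-oxocyclopentyl]methyl}carbamate | COC(=O)NC[C@H]1[C@H](C)[C@@H](O[Si](C)(C)C(C)(C)C)CC1=O | intermediate
11 | methyl N-{[(1R,2S,3S,5R)-3-[(tert-butyldimethylsilyl)oxy]-5-hydroxy-2-methyl-5-(prop-1-en-2-yl)cyclopentyl]methyl}carbamate (major carbinol epimer; either converges) | COC(=O)NC[C@H]1[C@H](C)[C@@H](O[Si](C)(C)C(C)(C)C)C[C@]1(O)C(C)=C | intermediate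
12 | methyl (6S,7S,7aS)-6-[(tert-butyldimethylsilyl)oxy]-4,7-dimethyl-1,3,5,6,7,7a-hexahydro-2H-cyclopenta[c]pyridine-2-carboxylate | COC(=O)N1C[C@H]2[C@H](C)[C@@H](O[Si](C)(C)C(C)(C)C)CC2=C(C)C1 | intermediate
13 | methyl (4R,4aS,6S,7S,7aR)-6-[(tert-butyldimethylsilyl)oxy]-4,7-dimethyloctahydro-2H-cyclopenta[c]pyridine-2-carboxylate | CC(C)(C)[Si](C)(C)O[C@H]1C[C@@H]2[C@@H](CN(C(=O)OC)C[C@@H]2C)[C@@H]1C | intermediate
14 | (4R,4aS,6S,7S,7aR)-6-[(tert-butyldimethylsilyl)oxy]-2,4,7-trimethyloctahydro-1H-cyclopenta[c]pyridine | CC(C)(C)[Si](C)(C)O[C@H]1C[C@@H]2[C@@H](CN(C)C[C@@H]2C)[C@@H]1C | intermediate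
15 | 6-epi-incarvilline, (4R,4aS,6S,7S,7aR)-2,4,7-trimethyloctahydro-1H-cyclopenta[c]pyridin-6-ol | O[C@H]1C[C@@H]2[C@@H](CN(C)C[C@@H]2C)[C@@H]1C | intermediate
16 | (E)-ferulic acid, (E)-3-(4-hydroxy-3-methoxyphenyl)prop-2-enoic acid | COc1cc(/C=C/C(=O)O)ccc1O | starting material
17 | (E)-3-{3-methoxy-4-[(4-methylbenzenesulfonyl)oxy]phenyl}prop-2-enoic acid | COc1cc(/C=C/C(=O)O)ccc1OS(=O)(=O)c1ccc(C)cc1 | intermediate
18 | (1α,2α,3β,4β)-2,4-bis{3-methoxy-4-[(4-methylbenzenesulfonyl)oxy]phenyl}cyclobutane-1,3-dicarboxylic acid (centrosymmetric α-truxillic type) | COc1cc([C@H]2[C@H](C(=O)O)[C@H](c3ccc(OS(=O)(=O)c4ccc(C)cc4)c(OC)c3)[C@H]2C(=O)O)ccc1OS(=O)(=O)c1ccc(C)cc1 | intermediate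
19 | mono-(incarvillin-6-yl) ester of 18 (one of the two diastereomers that arise from the enantiotopic carboxyl groups; both converge on 20) | COc1cc([C@H]2[C@H](C(=O)O[C@@H]3C[C@@H]4[C@@H](CN(C)C[C@@H]4C)[C@@H]3C)[C@H](c3ccc(OS(=O)(=O)c4ccc(C)cc4)c(OC)c3)[C@H]2C(=O)O)ccc1OS(=O)(=O)c1ccc(C)cc1 | intermediate (not isolated)
20 | di-O-tosylincarvillateine, bis[(4R,4aS,6R,7S,7aR)-2,4,7-trimethyloctahydro-1H-cyclopenta[c]pyridin-6-yl] ester of 18 | COc1cc([C@H]2[C@H](C(=O)O[C@@H]3C[C@@H]4[C@@H](CN(C)C[C@@H]4C)[C@@H]3C)[C@H](c3ccc(OS(=O)(=O)c4ccc(C)cc4)c(OC)c3)[C@H]2C(=O)O[C@@H]2C[C@@H]3[C@@H](CN(C)C[C@@H]3C)[C@@H]2C)ccc1OS(=O)(=O)c1ccc(C)cc1 | intermediate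
21 | mono-O-tosylincarvillateine (one of the two regioisomers; both converge on 22) | COc1cc([C@H]2[C@H](C(=O)O[C@@H]3C[C@@H]4[C@@H](CN(C)C[C@@H]4C)[C@@H]3C)[C@H](c3ccc(O)c(OC)c3)[C@H]2C(=O)O[C@@H]2C[C@@H]3[C@@H](CN(C)C[C@@H]3C)[C@@H]2C)ccc1OS(=O)(=O)c1ccc(C)cc1 | intermediate (not isolated)
22 | incarvillateine (CNP0283097.2) | COc1cc([C@H]2[C@H](C(=O)O[C@@H]3C[C@@H]4[C@@H](CN(C)C[C@@H]4C)[C@@H]3C)[C@H](c3ccc(O)c(OC)c3)[C@H]2C(=O)O[C@@H]2C[C@@H]3[C@@H](CN(C)C[C@@H]3C)[C@@H]2C)ccc1O | target

**Totals**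
Total step count: 15. Longest linear sequence: 12 steps (1 → 22 through steps 1–4, 6–11, 14 and 15); step 5 and steps 12–13 are side branches.

**Three steps most likely to fail**

Step 8 (transpositive cyclisation). The allyl cation can instead lose a proton to dienes, epimerise C7a through reversible elimination, or the acid can strip the silyl ether. Fallback, setting out from 11 and returning at 12: treat 11 with SOCl2 and pyridine in Et2O at 0 °C, where chlorosulfite collapse with allylic rearrangement gives the rearranged primary allylic chloride F1 as an E/Z mixture. Then close the ring by Tsuji–Trost allylic amination with Pd(PPh3)4 (5 mol %) and Cs2CO3 in THF at 50 °C. Zerovalent palladium ionises either geometric isomer to a π-allyl complex that equilibrates syn/anti, and the carbamate nitrogen attacks the CH2 terminus to give 12 under neutral, non-cationic conditions.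

Step 9 (hydrogenation). Facial selectivity rests on sterics alone, and double-bond migration on the catalyst could scramble C4. Fallback, setting out from 12 and returning at 20, which switches to hydroxyl-directed delivery:
- Desilylate 12 (Bu4NF, THF) to the homoallylic alcohol F2.
- Invert C6 by Mitsunobu reaction with 4-nitrobenzoic acid (PPh3, DIAD, THF) to the C6-inverted 4-nitrobenzoate F3.
- Methanolyse (K2CO3, MeOH) to the (6R)-alcohol F4, whose hydroxyl now lies on the same face as H-7a.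
- Hydrogenate with [Ir(cod)(PCy3)(py)]PF6 (5 mol %) and H2 in CH2Cl2, so that the coordinated hydroxyl steers both hydrogens to that face, giving the saturated (6R)-hydroxy carbamate F5.
- Reduce with LiAlH4 (THF, reflux) to incarvilline F6.
- Esterify 18 with 2.2 equiv of F6 with retention (EDC·HCl, DMAP, CH2Cl2, rt) to rejoin the route at 20.

Step 14 (double Mitsunobu). The carbinol is hindered by the adjacent methyl-bearing carbon, so elimination or a stalled second esterification is possible. Fallback, setting out from 15 and returning at 20: convert 15 with MsCl and Et3N in CH2Cl2 at 0 °C into 6-epi-incarvilline mesylate F7. Separately, stir 18 with Cs2CO3 in DMF to form the dicesium dicarboxylate F8. Heating F8 with 2.4 equiv of F7 in DMF at 60 °C gives 20 by SN2 carboxylate displacement with the same inversion at C6; the face needed for intramolecular attack by the ring nitrogen is blocked, so the amine does not interfere.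

**Further compounds**
F1 | step 8 | rearranged primary allylic chloride, methyl N-{[(1S,2S,3S)-3-[(tert-butyldimethylsilyl)oxy]-5-(1-chloropropan-2-ylidene)-2-methylcyclopentyl]methyl}carbamate (E/Z mixture) | COC(=O)NC[C@H]1[C@H](C)[C@@H](O[Si](C)(C)C(C)(C)C)CC1=C(C)CCl
F2 | step 9 | desilylated homoallylic alcohol, methyl (6S,7S,7aS)-6-hydroxy-4,7-dimethyl-1,3,5,6,7,7a-hexahydro-2H-cyclopenta[c]pyridine-2-carboxylate | COC(=O)N1C[C@H]2[C@H](C)[C@@H](O)CC2=C(C)C1
F3 | step 9 | C6-inverted 4-nitrobenzoate, methyl (6R,7S,7aS)-4,7-dimethyl-6-[(4-nitrobenzoyl)oxy]-1,3,5,6,7,7a-hexahydro-2H-cyclopenta[c]pyridine-2-carboxylate | COC(=O)N1C[C@H]2[C@H](C)[C@H](OC(=O)c3ccc(cc3)[N+](=O)[O-])CC2=C(C)C1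
F4 | step 9 | (6R)-alcohol, methyl (6R,7S,7aS)-6-hydroxy-4,7-dimethyl-1,3,5,6,7,7a-hexahydro-2H-cyclopenta[c]pyridine-2-carboxylate | COC(=O)N1C[C@H]2[C@H](C)[C@H](O)CC2=C(C)C1
F5 | step 9 | saturated (6R)-hydroxy carbamate, methyl (4R,4aS,6R,7S,7aR)-6-hydroxy-4,7-dimethyloctahydro-2H-cyclopenta[c]pyridine-2-carboxylate | O[C@@H]1C[C@@H]2[C@@H](CN(C(=O)OC)C[C@@H]2C)[C@@H]1C
F6 | step 9 | incarvilline, (4R,4aS,6R,7S,7aR)-2,4,7-trimethyloctahydro-1H-cyclopenta[c]pyridin-6-ol | O[C@@H]1C[C@@H]2[C@@H](CN(C)C[C@@H]2C)[C@@H]1C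
F7 | step 14 | 6-epi-incarvilline mesylate, (4R,4aS,6S,7S,7aR)-2,4,7-trimethyloctahydro-1H-cyclopenta[c]pyridin-6-yl methanesulfonate | CS(=O)(=O)O[C@H]1C[C@@H]2[C@@H](CN(C)C[C@@H]2C)[C@@H]1C
F8 | step 14 | dicesium dicarboxylate of 18 | [Cs+].[Cs+].COc1cc([C@H]2[C@H](C(=O)[O-])[C@H](c3ccc(OS(=O)(=O)c4ccc(C)cc4)c(OC)c3)[C@H]2C(=O)[O-])ccc1OS(=O)(=O)c1ccc(C)cc1
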